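Thursday's flask at 0 °C stops higher than Monday's at 6 °C, with target at 43.7% against 29.8% at 120 min, and both target columns are already flat at the first reading, 20.0 min.

| flask | starting material | second substrate | partner | protic impurity | free catalyst | temperature | remark | time |
|---|---|---|---|---|---|---|---|---|
| Thursday's | 1 M | 1 M | 1.2 M | 0.10 M | 5 mM | 0 °C | the very flask that is asked about, followed so far |  |
| Monday's | 1 M | 1 M | 1.2 M | 0.10 M | 5 mM | 6 °C | run made earlier |  |
| flask | 1.0 M | 1.00 M | 1.20 M | 0.100 M | 5.0 mM | 0 °C |  | 2.0 h |

| run | time / min | target / % | starting material / % |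
|---|---|---|---|
| Thursday's | 20.0 | 43.6 | 57.5 |
| Thursday's | 40.0 | 43.9 | 55.9 |
| Thursday's | 60.0 | 43.4 | 55.4 |
| Thursday's | 80.0 | 43.1 | 56.6 |
| Thursday's | 90.0 | 44.7 | 56.3 |
| Thursday's | 120 | 43.7 | 56.0 |
| Monday's | 20.0 | 30.6 | 69.7 |
| Monday's | 40.0 | 30.8 | 69.7 |
| Monday's | 60.0 | 31.0 | 69.8 |
| Monday's | 80.0 | 30.2 | 69.7 |
| Monday's | 90.0 | 29.9 | 69.9 |
| Monday's | 120 | 29.8 | 69.4 |

(scatter of a reading: 0.5 percentage points)

- grey: at 2.0 h add free catalyst, 100% of the amount charged, then wait 1.0 h
- violet: change nothing and wait 1.0 h more
- red: at 2.0 h add partner, 50.0% of the amount charged, then wait 1.0 h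
- blue: at 2.0 h raise the temperature by 10 K, then wait 1.0 h

- additions leave the volume as it is
- a reading or a percentage of target counts all its forms, free or not

- target, in percent of the starting material first charged, at 2.0 h
- the remedy with the largest gain of target, or "none" below 2 percentage points (grey / violet / red / blue / none)
- target present, in percent of the starting material first charged, after grey
- target present, in percent of the starting material first charged, after blue

I count Thursday's stop two ways. The starting material column leaves 56.0% at the last reading, while the target column, read as what has gone, leaves 56.3%. These are separate measurements and they agree within the scatter of 0.5 percentage points, so I trust the number and answer 43.7% for now.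

I bet that the catalyst stopped working, though these readings can't prove it. I assume that a given amount of catalyst, over its working life, converts in proportion to the starting material still there. Integrating that rate gives ln(charged/left) = reach × catalyst charged. So Thursday's starting material column gives 0.116 mM⁻¹ for the reach, the natural log of the fall in starting material per mM of catalyst charged. The target column gives 0.115 mM⁻¹. Monday's reach is smaller, 0.0731 mM⁻¹, so in my reading warmth costs reach.

For grey the two ways part. A fixed turnover number would double target to 87.4%, while the reach gives 68.6%, a gain of 25 points. The turnover count is the one that cheats, since it credits the second dose with as much target as the first, although the second dose meets 56.0% of the starting material. If the catalyst has stopped, partner and warmth have nothing to work through, so I commit to grey and keep blue at 43.7%.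

The forecast shares my answer for now and differs from my reckoning on the others. It says 43.7% for now, red as best, 43.7% after grey and 23% after blue, reading the plateau as a balance “rather than catalyst death, though the data cannot strictly exclude death”.

The flask gives 43.8%, and grey is best, ending at 63.5%, a gain of 20 points. Blue stays at 43.8% and red gains 0 points.

    starting material + free catalyst ⇌ catalyst intermediate A (K = 5.25 L mol⁻¹, k = 2.43 L mol⁻¹ s⁻¹, Ea = 37.0 kJ mol⁻¹, ΔH = −65.0 kJ mol⁻¹)
    partner + catalyst intermediate A → free catalyst + target (k = 1.19 L mol⁻¹ s⁻¹, Ea = 38.0 kJ mol⁻¹)
    second substrate + free catalyst ⇌ catalyst intermediate B (K = 0.840 L mol⁻¹, k = 6.20 L mol⁻¹ s⁻¹, Ea = 52.0 kJ mol⁻¹, ΔH = −2.00 kJ mol⁻¹)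
    partner + catalyst intermediate B → free catalyst + second product (k = 1.04 L mol⁻¹ s⁻¹, Ea = 40.0 kJ mol⁻¹)
    crystals ⇌ target, rate k5*(cs5 - [target]) while solid is left; crystals form when [target] > cs5 (solubility = 0.210 M, k = 0.0823 s⁻¹)
    partner + protic impurity → quenched reagent (k = 0.107 L mol⁻¹ s⁻¹, Ea = 42.0 kJ mol⁻¹)
    catalyst intermediate B → spent catalyst (k = 0.0203 s⁻¹, Ea = 66.0 kJ mol⁻¹)
    (constants at 0 °C)

Spent catalyst stands at 100% of the catalyst charged at 120 min. The same flask run without the binding of second substrate to free catalyst reaches 100% of target at 2.0 h instead of 43.8%, which makes that binding the main reason target stops short. Target after grey implies a reach of 0.101 mM⁻¹, lower than Thursday's 0.116 mM⁻¹. For the neighbour charged with 0.0085 M of free catalyst, Thursday's reach gives 62.7%, and that neighbour gives 59.3%.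

The runs are simulated on assumed constants; noise was put on by code.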